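**Retrosynthetic overview**
- The nitrogen ring closes last: the C1=N bond and the C3 stereocentre come from an achiral 1,5-diketone by (R)-selective transaminase monoamination and spontaneous cyclocondensation (no Bischler–Napieralski step).
- The diketone comes from an ortho-allyl aryl ketone (Wacker oxidation), made in one pot from a fluoro-biaryl by aryne carbomagnesiation and acetylation.
- The biaryl bond is not made by aryl–aryl coupling: the methyl/methoxy-bearing naphthalene ring is built onto a benzylic carbon of ring B by 3-methoxybenzyne insertion into a 3-aryl-2,4-pentanedione, then aldol aromatisation and O-methylation.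
- The 3-aryl-2,4-pentanedione comes from 2-fluoro-6-iodoanisole and acetylacetone.
- Ring order: ring B (bought) → substituted naphthalene ring, annulated onto the aryne-derived benzo ring → nitrogen ring.

Assumption: the SMILES fixes only C3 (R) and leaves the biaryl axis undefined, so the route controls C3 and accepts the axis as formed (two atropo-diastereomers, separable by chromatography if one is wanted).

**Step 1**
Reactants: 1 2-fluoro-6-iodoanisole (1-fluoro-3-iodo-2-methoxybenzene); 2 acetylacetone (pentane-2,4-dione)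
Product: 3 3-(3-fluoro-2-methoxyphenyl)pentane-2,4-dione
Conditions: CuI (10 mol%), L-proline (20 mol%), Cs2CO3, DMSO, 45 °C
Reagents that add atoms: none
Why: CuI/L-proline-catalysed Ullmann–Hurtley C-arylation of the acetylacetone enolate by the aryl iodide, run at 45 °C where the C–F bond is inert and retro-Claisen deacetylation of the product is slow; no stereocentre is formed.

**Step 2**
Reactants: 3 3-(3-fluoro-2-methoxyphenyl)pentane-2,4-dione; 4 3-methoxy-2-(trimethylsilyl)phenyl trifluoromethanesulfonate
Product: 7 4-(3-fluoro-2-methoxyphenyl)-8-methoxy-3-methylnaphthalen-1-ol, via 3-methoxybenzyne 5 (not isolated), via 1-(2-acetyl-3-methoxyphenyl)-1-(3-fluoro-2-methoxyphenyl)propan-2-one 6 (not isolated)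
Conditions: CsF (3 equiv), MeCN, 80 °C; then aq KOH, MeOH, 60 °C, same pot
Reagents that add atoms: none
Why: Aryne acyl-alkylation (C–C σ-bond insertion) followed by intramolecular aldol condensation: the diketone carbon adds to the aryne carbon meta to OMe, the aryl anion ortho to OMe takes over one acetyl group through a benzocyclobutenoxide, and base then condenses that aryl methyl ketone onto the remaining aliphatic ketone and aromatises, so the peri-dioxygenated 1-naphthol and the biaryl bond arise with fixed regiochemistry.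

**Step 3**
Reactants: 7 4-(3-fluoro-2-methoxyphenyl)-8-methoxy-3-methylnaphthalen-1-ol
Product: 8 1-(3-fluoro-2-methoxyphenyl)-4,5-dimethoxy-2-methylnaphthalene
Conditions: MeI, K2CO3, DMF, 40 °C
Reagents that add atoms: iodomethane, CI
Why: Williamson O-methylation of the only acidic site, the naphthol, with warming to overcome the peri hydrogen bond.

**Step 4**
Reactants: 8 1-(3-fluoro-2-methoxyphenyl)-4,5-dimethoxy-2-methylnaphthalene
Product: 12 1-[3-(4,5-dimethoxy-2-methylnaphthalen-1-yl)-2-methoxy-6-(prop-2-en-1-yl)phenyl]ethan-1-one, via ortho-lithiated fluoroarene 9 (not isolated), via 4-naphthyl-3-methoxybenzyne 10 (not isolated), via arylmagnesium bromide 11 (not isolated)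
Conditions: s-BuLi (1.1 equiv), THF, −78 °C; allylMgBr (3 equiv), −78 → 0 °C; then cannulate into Ac2O (10 equiv), THF, −78 °C → rt
Reagents that add atoms: allylmagnesium bromide, C=CC[Mg]Br; acetic anhydride, CC(=O)OC(C)=O
Why: Three-component aryne coupling: fluorine-directed ortho-lithiation at the only ring-B C–H next to F, LiF loss to the 3-methoxyaryne, carbomagnesiation by the allyl Grignard at the carbon remote from OMe, and Grignard acylation of the resulting OMe-flanked arylmagnesium by excess Ac2O at low temperature.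

**Step 5**
Reactants: 12 1-[3-(4,5-dimethoxy-2-methylnaphthalen-1-yl)-2-methoxy-6-(prop-2-en-1-yl)phenyl]ethan-1-one
Product: 13 1-[2-acetyl-4-(4,5-dimethoxy-2-methylnaphthalen-1-yl)-3-methoxyphenyl]propan-2-one
Conditions: PdCl2 (10 mol%), CuCl (1 equiv), O2 (1 atm), DMF/H2O 7:1, rt
Reagents that add atoms: water, O
Why: Tsuji–Wacker oxidation: Markovnikov hydroxypalladation of the terminal alkene gives the methyl ketone, with O2 as terminal oxidant, under near-neutral conditions that leave the aldol-prone 1,5-diketone and the electron-rich naphthalene untouched.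

**Step 6**
Reactants: 13 1-[2-acetyl-4-(4,5-dimethoxy-2-methylnaphthalen-1-yl)-3-methoxyphenyl]propan-2-one
Product: 15 (3R)-7-(4,5-dimethoxy-2-methylnaphthalen-1-yl)-8-methoxy-1,3-dimethyl-3,4-dihydroisoquinoline, via (R)-amino ketone 14 (not isolated)
Conditions: (R)-selective ω-transaminase (ATA-117 type), pyridoxal 5'-phosphate (1 mM), isopropylamine (1 M), triethanolamine buffer pH 8.5, 20% DMSO, 40 °C, 24–48 h
Reagents that add atoms: isopropylamine, CC(C)N
Why: Biocatalytic asymmetric transamination followed by spontaneous intramolecular imine condensation: the enzyme aminates only the unhindered arylacetone carbonyl (the di-ortho-substituted aryl ketone does not fit), delivers nitrogen to one face to set C3 as R, and ring closure onto the neighbouring aryl ketone pulls the equilibrium to the 3,4-dihydroisoquinoline.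

**Compound list**
1 | 2-fluoro-6-iodoanisole | COc1c(F)cccc1I | starting material
2 | acetylacetone | CC(=O)CC(C)=O | starting material
3 | 3-(3-fluoro-2-methoxyphenyl)pentane-2,4-dione | COc1c(F)cccc1C(C(C)=O)C(C)=O | intermediate
4 | 3-methoxy-2-(trimethylsilyl)phenyl trifluoromethanesulfonate | COc1cccc(OS(=O)(=O)C(F)(F)F)c1[Si](C)(C)C | starting material
5 | 3-methoxybenzyne | COC1=CC=CC#C1 | intermediate
6 | 1-(2-acetyl-3-methoxyphenyl)-1-(3-fluoro-2-methoxyphenyl)propan-2-one | COc1c(F)cccc1C(C(C)=O)c1cccc(OC)c1C(C)=O | intermediate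
7 | 4-(3-fluoro-2-methoxyphenyl)-8-methoxy-3-methylnaphthalen-1-ol | COc1c(-c2c(C)cc(O)c3c(OC)cccc23)cccc1F | intermediate
8 | 1-(3-fluoro-2-methoxyphenyl)-4,5-dimethoxy-2-methylnaphthalene | COc1c(-c2c(C)cc(OC)c3c(OC)cccc23)cccc1F | intermediate
9 | [4-(4,5-dimethoxy-2-methylnaphthalen-1-yl)-2-fluoro-3-methoxyphenyl]lithium | COc1c(-c2c(C)cc(OC)c3c(OC)cccc23)ccc([Li])c1F | intermediate
10 | 4-(4,5-dimethoxy-2-methylnaphthalen-1-yl)-3-methoxybenzyne | COC1=C(-c2c(C)cc(OC)c3c(OC)cccc23)C=CC#C1 | intermediate
11 | [3-(4,5-dimethoxy-2-methylnaphthalen-1-yl)-2-methoxy-6-(prop-2-en-1-yl)phenyl]magnesium bromide | COc1c(-c2c(C)cc(OC)c3c(OC)cccc23)ccc(CC=C)c1[Mg]Br | intermediate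
12 | 1-[3-(4,5-dimethoxy-2-methylnaphthalen-1-yl)-2-methoxy-6-(prop-2-en-1-yl)phenyl]ethan-1-one | COc1c(-c2c(C)cc(OC)c3c(OC)cccc23)ccc(CC=C)c1C(C)=O | intermediate
13 | 1-[2-acetyl-4-(4,5-dimethoxy-2-methylnaphthalen-1-yl)-3-methoxyphenyl]propan-2-one | COc1c(-c2c(C)cc(OC)c3c(OC)cccc23)ccc(CC(C)=O)c1C(C)=O | intermediate
14 | 1-{6-[(2R)-2-aminopropyl]-3-(4,5-dimethoxy-2-methylnaphthalen-1-yl)-2-methoxyphenyl}ethan-1-one | COc1c(-c2c(C)cc(OC)c3c(OC)cccc23)ccc(C[C@@H](C)N)c1C(C)=O | intermediate
15 | (3R)-7-(4,5-dimethoxy-2-methylnaphthalen-1-yl)-8-methoxy-1,3-dimethyl-3,4-dihydroisoquinoline (CNP0168311.1) | COc1c(-c2c(C)cc(OC)c3c(OC)cccc23)ccc2c1C(C)=N[C@H](C)C2 | target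

**Totals**
Total step count: 6. Longest linear sequence: 6 steps (1 → 3 → 7 → 8 → 12 → 13 → 15).

**Three steps most likely to fail, with fallbacks**

Step 2. The hindered α-aryl diketone may stop at simple α- or O-arylation instead of inserting, or the aldol may close the other way to a 2-naphthol. The fallback sets out from 3 and comes back at 7. Compound 3 is deacetylated by retro-Claisen cleavage (aq NaOH, EtOH, 60 °C) to 1-(3-fluoro-2-methoxyphenyl)propan-2-one F1. F1 is then α-arylated at its benzylic CH2 with commercial 1-(2-bromo-6-methoxyphenyl)ethan-1-one (Pd(OAc)2, 2-dicyclohexylphosphino-2',4',6'-triisopropylbiphenyl, NaOtBu, toluene, 90 °C). This gives the same diketone 6 by a regiochemically unambiguous C–C coupling, and 6 closes under the basic conditions to naphthol 7.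

Step 4. The OMe/allyl-flanked arylmagnesium 11 may acylate poorly or be over-allylated. The fallback sets out from 8 and comes back at 12. Intermediate 11 is generated as before but quenched with I2 to give 1-[3-iodo-2-methoxy-4-(prop-2-en-1-yl)phenyl]-4,5-dimethoxy-2-methylnaphthalene F2. Stille coupling of F2 with tributyl(1-ethoxyvinyl)stannane (Pd(PPh3)4, CuI, CsF, DMF, 80 °C) gives 1-[3-(1-ethoxyethenyl)-2-methoxy-4-(prop-2-en-1-yl)phenyl]-4,5-dimethoxy-2-methylnaphthalene F3. Hydrolysis of F3 with 1 M HCl in THF gives ketone 12.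

Step 6. The transaminase may not accept the bulky biaryl ketone. The fallback sets out from 13 and comes back at 14, which cyclises to 15. Diketone 13 is condensed at its unhindered ketone with (R)-tert-butanesulfinamide (Ti(OEt)4, THF, 60 °C) to (R)-N-{1-[2-acetyl-4-(4,5-dimethoxy-2-methylnaphthalen-1-yl)-3-methoxyphenyl]propan-2-ylidene}-2-methylpropane-2-sulfinamide F4. Reduction with NaBH4 (THF, −48 °C) gives (R)-N-{(2R)-1-[2-acetyl-4-(4,5-dimethoxy-2-methylnaphthalen-1-yl)-3-methoxyphenyl]propan-2-yl}-2-methylpropane-2-sulfinamide F5. The diastereoselectivity is expected to be modest because CH2Ar and CH3 differ little in size, so F5 is purified by chromatography; the (S)-auxiliary is used if the facial sense proves reversed. HCl in MeOH followed by NaHCO3 releases amine 14.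

**Further compounds**
F1 | step 2 | 1-(3-fluoro-2-methoxyphenyl)propan-2-one | COc1c(F)cccc1CC(C)=O
F2 | step 4 | 1-[3-iodo-2-methoxy-4-(prop-2-en-1-yl)phenyl]-4,5-dimethoxy-2-methylnaphthalene | COc1c(-c2c(C)cc(OC)c3c(OC)cccc23)ccc(CC=C)c1I
F3 | step 4 | 1-[3-(1-ethoxyethenyl)-2-methoxy-4-(prop-2-en-1-yl)phenyl]-4,5-dimethoxy-2-methylnaphthalene | COc1c(-c2c(C)cc(OC)c3c(OC)cccc23)ccc(CC=C)c1C(=C)OCC
F4 | step 6 | (R)-N-{1-[2-acetyl-4-(4,5-dimethoxy-2-methylnaphthalen-1-yl)-3-methoxyphenyl]propan-2-ylidene}-2-methylpropane-2-sulfinamide | COc1c(-c2c(C)cc(OC)c3c(OC)cccc23)ccc(CC(C)=N[S@](=O)C(C)(C)C)c1C(C)=O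
F5 | step 6 | (R)-N-{(2R)-1-[2-acetyl-4-(4,5-dimethoxy-2-methylnaphthalen-1-yl)-3-methoxyphenyl]propan-2-yl}-2-methylpropane-2-sulfinamide | COc1c(-c2c(C)cc(OC)c3c(OC)cccc23)ccc(C[C@@H](C)N[S@](=O)C(C)(C)C)c1C(C)=O
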